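A small charge of solid substrate, 0.012 M in ash, stands at 30 °C with partner at 0.0600 M. We want the target it holds after 8.0 h, and where it ranks among the other flasks.

| flask | solid substrate | partner | temperature | remark | time |
|---|---|---|---|---|---|
| Saturday's | 0.050 M | 0.0097 M | 48 °C | run made earlier |  |
| Tuesday's | 0.050 M | 0.036 M | 86 °C | run made earlier |  |
| Monday's | 0.050 M | 0.13 M | 48 °C | run made earlier |  |
| Friday's | 0.053 M | 0.040 M | 86 °C | run made earlier |  |
| maple | 0.050 M | 0.0400 M | 70 °C |  | 8.0 h |
| ash | 0.012 M | 0.0600 M | 30 °C |  | 8.0 h |
| cedar | 0.20 M | 0.120 M | 90 °C |  | 8.0 h |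
| alder | 0.012 M | 0.0120 M | 30 °C |  | 8.0 h |
| elm | 0.080 M | 0.0100 M | 100 °C |  | 8.0 h |

- Saturday's (time / h: target / %, solid substrate / %): 1.33: 10.8, 29.1; 2.50: 15.7, 15.3; 4.00: 17.4, 4.8; 8.00: 16.8, 0; 20.0: 16.6, 0
- Tuesday's (time / h: target / %, solid substrate / %): 0.250: 18.2, 70.6; 0.667: 40.1, 28.9; 1.00: 48.4, 7.1; 2.00: 48.1, 0; 2.50: 46.9, 0
- Monday's (time / h: target / %, solid substrate / %): 3.00: 96.5, 0; 8.00: 96.5, 0.2; 15.0: 97.7, 0; 20.0: 95.8, 0.1
- Friday's (time / h: target / %, solid substrate / %): 0.200: 14.2, 77.1; 0.417: 28.8, 55.0; 0.667: 40.4, 32.1; 1.33: 52.1, 0.2; 2.50: 49.4, 0

(standard deviation of a reading: 0.5 percentage points)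

- as a solid, counted per litre of solution: solid substrate
- the numbers in the tables scatter with a standard deviation of 0.5 percentage points
- at the start none of the solid substrate is in solution
- what has only dissolved of solid substrate counts as not reacted

- the flasks put in order of amount of target, in percent of the solid substrate charged, best first, at 8.0 h (maple / ash / cedar / alder / elm)
- the amount of target, in percent of the solid substrate charged of the flask you put first, at 8.0 h
- the amount of target, in percent of the solid substrate charged of the flask you put last, at 8.0 h

Two facts about ash pull apart. Its partner covers the substrate 5.00 times, more cover than the 2.60 times of Monday's run, which held 96.5 % target by 3.00 h. Yet ash has less partner per litre, and is colder, 30 °C against 48 °C. Cover tells how much target can form, not how fast, so we need a rate.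

We define k as target made per hour, divided by mean dissolved substrate and mean partner, and read it from the first stretch of a run. Mean partner is the charge less half the target made. For dissolved substrate we take what is neither solid nor target, an upper limit, and replace its curve by a mean. Tuesday's stretch of 0.250 h is short, so we take the mean as half the end value, giving 413 /M/h. Saturday's curve has already bent, standing at 60.1 % at 1.33 h and 69.0 % at 2.50 h. Its mean therefore lies near 0.7 of the end value, giving 27.6 /M/h. Those two values give an activation energy of 68.3 kJ/mol, and from it the uptake constant at 30 °C, k_c = 6.03 /M/h.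

In ash the partner is in excess, so the uptake is pseudo-first-order. Counting the forward step by itself, with partner as charged, our half-life of dissolved substrate in ash is 1.91 h, shorter than the 8.0 h allowed, and with the whole charge taken as dissolved from the start we reckon 94.5 % target.

The forecast gave ash > alder > maple > cedar > elm, with 85 % for ash and 5.5 % for elm, on the ground “dilute with excess partner”. Our figure for ash is higher than its figure.

The flasks give ash > maple > cedar > alder > elm, with 3.92 % target in elm.

    solid substrate ⇌ dissolved substrate, rate k1*(cs1 - [dissolved substrate]) while solid is left; crystals form when [dissolved substrate] > cs1 (solubility = 34.0 mM, k = 2.00 /h)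
    dissolved substrate + partner ⇌ target (K = 190 /M, k = 140 /M/h, Ea = 67.0 kJ/mol, ΔH = −32.0 kJ/mol)
    2 dissolved substrate → side product (k = 3.40 /M/h, Ea = 56.0 kJ/mol)
    (constants at 70 °C)

Ash stands first at 90.2 %, with 8.97 % of its charge still dissolved substrate at 8.00 h. Alder has the same substrate charge and temperature, but its partner, 0.0120 M, equals that charge, so we let the two fall together. The fraction turned into target is then N over one plus N, where N is k_c times the charge times the time. At alder's 30 °C, k_c is 6.03 /M/h, so N is 0.579, which reckons 36.7 %, and alder stands at 35.9 %.

The runs are calculated on assumed constants; scatter was added.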